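## Analysis of the target

The target is a spiro[4.5]decene in which ring B is the cyclopentane C1–C5 and ring A is the cyclohexene C5, C6, C7=C8, C9, C10; C1 carries the eight-carbon chain C11–C16 (methyl branches on C11 and C15, primary acetate on C16), C4 and C8 carry methyl groups, and C9 carries a secondary allylic hydroxyl. Of the six stereocentres, C1 (R), C4 (S) and the quaternary spiro carbon C5 (S) are contiguous on ring B, C9 (S) lies on ring A, C11 (R) is acyclic but bonded to C1, and C15 (S) is remote and best bought. On ring B the side chain at C1 and the methyl group at C4 are trans; of the two ring A methylenes on C5, the allylic C6 lies on the face of the side chain and C10 on the face of the C4 methyl, and the C9 oxygen points to the side of ring A that faces C1. C5 is stereogenic only because C6 and C10 differ further out in ring A, so it cannot be set by simple steric arguments on ring B; this, the two tertiary centres flanking it and the acyclic C11 next to C1 make up the main difficulty. The sensitive groups are the allylic alcohol with its trisubstituted alkene (ionisation or dehydration under acid), the primary acetate beside a free secondary hydroxyl, and C1 for as long as C11 is a nitrile or carbonyl carbon. The strategy rests on reading ring A as a masked 2-methylanisole: the C9 oxygen and the C8 methyl sit on adjacent carbons, and C5 is meta to C9 and para to C8. Carbanions attack anisole–Cr(CO)3 complexes meta to the methoxy group, so a carbanion at C1, tethered through C2–C3–C4 to the arene ipso carbon, closes ring B at C5. The dienol ether that results unmasks as the C7=C8–C9 enone, which puts the ring A oxygen and alkene in place without a separate oxidation.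

## Retrosynthetic reasoning

**O16 acetyl and the silyl ethers.** Target 27 is traced to diol 26 by removing the acetyl group. The forward step must acylate the primary hydroxyl and leave the hindered secondary allylic one at C9. Diol 26 is the doubly desilylated form of 25, so both oxygens pass through the organometallic steps as silyl ethers and are released together.

**C13–C14.** Compound 25 is cut between two methylene carbons that carry no function in the target. This cut isolates the remote C15 stereocentre in a three-carbon piece available in enantiopure form. The fragments are tosylate 21 and alkylmagnesium bromide 24, which comes from bromide 23 and bromo alcohol 22. The forward reaction is a Li2CuCl4-catalysed coupling of two primary sp3 carbons that touches neither C11 nor C15.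

**C11–H and C11=C12.** Tosylate 21 and alcohol 20 come from ester 19. The C11 stereocentre of 19 is traced to the C11=C12 double bond of E-enoate 18 (conjugate reduction), and that bond to the carbonyl group of methyl ketone 17 (phosphonate olefination). Making C11 trigonal lets a chiral catalyst set it independently of the crowded ring. The forward steps need E geometry at a hindered ketone and hydride delivery to one face of C11.

**C11–CH3 and C1.** Ketone 17 is traced to nitrile 14 by cutting the bond between C11 and its methyl group, which turns C11 into the nitrile carbon (forward through ketimine 15). C1 is α to the carbonyl at the ketone stage and can be equilibrated there through cis ketone 16, so the ring closure does not have to control C1.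

**C9.** Nitrile 14 is the silyl ether of 13, and 13 is traced to enone 12 by turning the C9 carbinol into a carbonyl group. The forward step is a CBS reduction of a 2-methylcyclohexenone under reagent control.

**C1–C5 (key disconnection).** Enone 12 is cut between the nitrile α-carbon and the spiro carbon. This single cut opens ring B and returns ring A to an aromatic ring, giving complex 9. No other cut removes the quaternary centre and accounts for the ring A functionality at once. Forward, the C1 carbanion must add to the ipso carbon anti to the metal, which sets C5 in adduct 10, and acid must then turn the dienyl complex into 12 by way of methoxydiene 11.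

**Metal–arene bond.** Complex 9 comes from nitrile 8 by complexation. The benzylic centre cannot steer the metal to one arene face, so the forward step includes a separation by metal face. Material complexed on the wrong face is decomplexed to 8 and resubmitted.

**C1–C2 and C4–aryl.** Nitrile 8 is cut at C1–C2 into iodide 5 and acetonitrile 6, which reacts as its lithio derivative 7. Iodide 5 comes from alcohol 4 and ester 3. Ester 3 is cut at the aryl–C4 bond into boronic acid 1 and ethyl crotonate 2. The forward [Rh(nbd)2]BF4–(R)-BINAP-catalysed conjugate addition sets C4, the only stereocentre made before the key step.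

## Alternatives that were turned down

Alternative 1: conjugate methylation with spiro-allylation.
- Disconnection: the C5–C6 bond of ring A and the C4–methyl bond, leading to cyclopentenone A2. In A2 the C6–C10 chain, with the C9 silyl ether and an allylic acetate at C6, hangs on the enone α-carbon (the future C5).
- Forward key step: Cu(OTf)2 with a phosphoramidite ligand catalyses the asymmetric conjugate addition of Me3Al at C4 and gives a regiodefined aluminium enolate at C5. Pd(PPh3)4, a zerovalent palladium catalyst, ionises the allylic acetate, and the enolate closes ring A at the allyl terminus C6 to give spiro ketone A1.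
- For: C4 is set by a catalyst. C5 follows from C4, because the allyl unit should enter anti to the new methyl group, which is the relation in the target. No diastereomeric metal complexes need separating. On control of C4 and C5 this route is stronger than the chosen one.
- Against: 2-substituted cyclopentenones are poor acceptors, and the trapped enolate must form a quaternary centre. A1 ends with a carbonyl at C1 beside the quaternary C5, so the whole C11–C16 chain must be attached at a neopentyl ketone. C1 and C11 are then created afterwards, with the C1 hydrogen delivered to the ring face that already carries the C4 methyl and C10. A2 needs its own synthesis with the C9 stereocentre and a Z-trisubstituted alkene.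
- Comparison: the chosen route is weaker on C5 control. In exchange it puts a carbon substituent on C1 (the nitrile carbon, which becomes C11) in the ring-forming step and takes the ring A oxidation pattern directly from the arene.

Alternative 2: chirality-transferring intramolecular ene reaction.
- Disconnection: the C4–C5 bond, with the hydrogen of the C4 methyl returned to C9 (retro-ene). The precursor is 1,6-diene A4, a 3-silyloxycyclohexene whose C5 carries C1 with the complete side chain and a butenyl arm ending in the vinyl group C4=CH2.
- Forward key step: heating to about 250–280 °C in a sealed tube. The vinyl group adds to C5 while the C9 hydrogen moves suprafacially to the vinyl terminus. This forms C4–C5, ring B, the C4 methyl and the C9=C10 silyl enol ether A3.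
- For: the route is fully convergent, with C11, C15 and the whole chain in place before ring closure. It needs no metal, and the C9 stereocentre relays its configuration to C5. On convergence it is stronger than the chosen route.
- Against: A4 contains C1 and C11 as an acyclic vicinal pair plus C9, all to be built before the key step can be tried. An unactivated vinyl enophile needs forcing temperatures, and the outcome at C4 relative to C1 depends on a small endo/exo difference. A3 lacks the C8 methyl and the C7=C8 alkene, so enol ether cleavage, methylation at C8, dehydrogenation and reduction at C9 follow. The C9 stereocentre used for the transfer has to be made a second time.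
- Comparison: the chosen route builds the chain linearly after ring closure, but ring A arrives complete and C9 is set once.

Alternative 3: alkyne insertion into a spirocyclobutanone.
- Disconnection: the C8–C9 and C6–C7 bonds. Ring A is traced to spirocyclobutanone A6 (ring B with side chain and C4 methyl complete, C9 as the four-ring ketone, C6 and C10 as its two methylene arms on C5) and silylpropyne A7.
- Forward key step: Ni(cod)2, a zerovalent nickel source, with a phosphine couples the carbonyl and the alkyne oxidatively, one acyl–CH2 bond is cleaved by β-carbon elimination, and reductive elimination gives the 7-silyl-8-methyl enone A5.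
- For: ring A with its C8 methyl and enone is made in one catalytic, late and convergent step. The tertiary centres of ring B and the side chain are settled beforehand on a simple cyclopentane. In step economy at the end it is stronger than the chosen route.
- Against: in A6 the spiro carbon is not stereogenic, because its two ketone arms are identical. C5 becomes a stereocentre only through the choice of which arm nickel cleaves. The only difference the catalyst sees is C1 against C4, one bond away, so a mixture of C5 epimers is likely. The alkyne must also insert with its methyl-bearing carbon at the carbonyl, and the silyl group must be removed afterwards.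
- Comparison: the chosen route defines C5 through a discrete stereochemical element, the metal face of complex 9. It also fixes the regiochemistry of ring A through the substitution pattern of the arene.

Key step: step 6

Remarks on the chemistry:
- Spiro compounds are numbered as in the target (C1 side-chain carbon, C4 methyl-bearing carbon, C5 spiro carbon, C9 oxygen-bearing carbon). Arene carbons are primed (C1' ipso, C3' OMe, C4' CH3).
- Compounds 1 and 22 are taken as catalogue compounds.
- Step 5 complexes both arene faces. Only the face isomer 9 is carried on, and the other-face complex is decomplexed to 8 and resubmitted.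
- Step 6 is expected to give 12 together with its C1 epimer (nitrile cis to the C4 methyl). The pair is not separated: the epimer passes through steps 7 and 8 in the same way, and both series converge on ketone 17 in step 9 through cis ketone 16. The structures and descriptors written for 12, 13 and 14 are those of the 1,4-trans series.

## Route

Step 1
Reactants: 1 (3-methoxy-4-methylphenyl)boronic acid; 2 ethyl (E)-but-2-enoate
Product: 3 ethyl (3S)-3-(3-methoxy-4-methylphenyl)butanoate
Conditions: [Rh(nbd)2]BF4 (1 mol %), (R)-BINAP (1.1 mol %), Et3N, 1,4-dioxane/H2O (10:1), 30 °C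
Reagents that add atoms: none
Why: Hayashi–Miyaura asymmetric 1,4-addition; transmetallation gives an aryl complex of monovalent rhodium that inserts the crotonate C=C on the enantioface selected by (R)-BINAP, and water protonates the rhodium enolate; this ligand hand is expected to give the (S)-3-arylbutanoate and so to set C4.

Step 2
Reactants: 3 ethyl (3S)-3-(3-methoxy-4-methylphenyl)butanoate
Product: 4 (3S)-3-(3-methoxy-4-methylphenyl)butan-1-ol
Conditions: LiAlH4, THF, 0 °C
Reagents that add atoms: none
Why: Hydride reduction of the ester to the primary alcohol; the benzylic stereocentre is not acidic under these conditions and is carried unchanged.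

Step 3
Reactants: 4 (3S)-3-(3-methoxy-4-methylphenyl)butan-1-ol
Product: 5 4-[(2S)-4-iodobutan-2-yl]-2-methoxy-1-methylbenzene
Conditions: I2, PPh3, imidazole, CH2Cl2, 0 °C → rt
Reagents that add atoms: iodine, II
Why: Appel-type iodination (Garegg–Samuelsson conditions); iodide displaces the oxyphosphonium group at the primary carbon by SN2, and no stereocentre is involved.

Step 4
Reactants: 5 4-[(2S)-4-iodobutan-2-yl]-2-methoxy-1-methylbenzene; 6 acetonitrile
Product: 8 (5S)-5-(3-methoxy-4-methylphenyl)hexanenitrile, via LiCH2CN 7 (not isolated)
Conditions: 6 (4 equiv), n-BuLi (4 equiv), THF, −78 °C; then 5, −78 °C → rt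
Reagents that add atoms: none
Why: SN2 alkylation of the small nitrile-stabilised carbanion by the primary iodide forms the C1–C2 bond; the excess of carbanion suppresses a second alkylation.

Step 5
Reactants: 8 (5S)-5-(3-methoxy-4-methylphenyl)hexanenitrile
Product: 9 tricarbonyl{η6-(5S)-5-(3-methoxy-4-methylphenyl)hexanenitrile}chromium with the metal on the arene face from which C1'→C2'→C3'(OMe)→C4'(CH3) runs clockwise
Conditions: Cr(CO)6, n-Bu2O/THF (10:1), reflux, argon, dark; chromatography or crystallisation
Reagents that add atoms: hexacarbonylchromium, [Cr].[C-]#[O+].[C-]#[O+].[C-]#[O+].[C-]#[O+].[C-]#[O+].[C-]#[O+]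
Why: Thermal arene complexation (three CO ligands exchanged for the η6-arene); the benzylic centre gives no facial bias, so 9 and the complex with chromium on the other arene face are expected in similar amounts, and as diastereomers they should be separable, the assignment being secured by X-ray analysis of the crystalline complex. The other-face complex is not lost: I2 in Et2O releases nitrile 8 from it for another pass through this step.

Step 6
Reactants: 9 tricarbonyl{η6-(5S)-5-(3-methoxy-4-methylphenyl)hexanenitrile}chromium (face as defined in step 5)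
Product: 12 (1S,4S,5S)-4,8-dimethyl-9-oxospiro[4.5]dec-7-ene-1-carbonitrile, via Li[(η5-dienyl)Cr(CO)3] adduct 10 (not isolated), via methoxydiene 11 (not isolated)
Conditions: LiN(iPr)2 (1.1 equiv), THF, −78 °C; CF3CO2H (5 equiv), −78 °C → rt; conc. aq. NH3; then 3 M aq. HCl, THF, rt
Reagents that add atoms: water, O
Why: LiN(iPr)2 removes a proton α to the nitrile at C1, and the carbanion adds to the ipso carbon C5 on the face opposite chromium, giving the anionic η5-cyclohexadienyl complex 10 that spans C6–C10. CF3CO2H protonates 10 through the metal at a dienyl terminus, ammonia displaces the diene from chromium to give 11, and aqueous acid hydrolyses the enol ether to the enone, whose alkene can only lie at C7=C8 because C5 is quaternary. The closest known reaction type is the addition of nitrile-stabilised carbanions to anisole–Cr(CO)3 complexes meta to the methoxy group, followed by protonation and hydrolysis to cyclohexenones, including intramolecular spiro closures through a three-carbon tether. Ring B closes in a 5-exo-trig mode onto the complexed arene. C5 is controlled by the metal face: C1 enters anti to chromium, so with the face defined in 9 the C10 arm ends on the ring B face that carries the C4 methyl and the C6 arm on the opposite face. C1 is not controlled, so 12 is expected together with its C1 epimer, and C1 is set in step 9. The step needs ipso attack rather than ortho attack, which the meta-directing methoxy group at C9, the para methyl group and the tether length secure, with the acid quench at −78 °C keeping the kinetic spiro adduct. It also needs deprotonation at C1 rather than at the benzylic C4, which the greater kinetic acidity of the unhindered CH2 next to the nitrile over the tertiary benzylic C–H should secure.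

Step 7
Reactants: 12 (1S,4S,5S)-4,8-dimethyl-9-oxospiro[4.5]dec-7-ene-1-carbonitrile
Product: 13 (1S,4S,5S,9S)-9-hydroxy-4,8-dimethylspiro[4.5]dec-7-ene-1-carbonitrile
Conditions: (R)-2-methyl-CBS-oxazaborolidine (20 mol %), catecholborane, toluene, −78 °C
Reagents that add atoms: none
Why: CBS reduction under catalyst control; the α-methylated alkenyl side (C8) acts as the large group, and the (R)-catalyst delivers hydride to the carbonyl face that gives 9S, with 1,2-selectivity and an inert nitrile at this temperature; the C1 epimer that accompanies 12 is reduced in the same sense.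

Step 8
Reactants: 13 (1S,4S,5S,9S)-9-hydroxy-4,8-dimethylspiro[4.5]dec-7-ene-1-carbonitrile
Product: 14 (1S,4S,5S,9S)-9-{[tert-butyl(dimethyl)silyl]oxy}-4,8-dimethylspiro[4.5]dec-7-ene-1-carbonitrile
Conditions: TBSOTf, 2,6-lutidine, CH2Cl2, −78 → 0 °C
Reagents that add atoms: tert-butyldimethylsilyl trifluoromethanesulfonate, CC(C)(C)[Si](C)(C)OS(=O)(=O)C(F)(F)F
Why: Silylation of the hindered secondary allylic alcohol with the reactive silyl triflate; the ether protects O9 against the organometallic and basic steps that follow, and the accompanying C1 epimer is silylated likewise.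

Step 9
Reactants: 14 (1S,4S,5S,9S)-9-{[tert-butyl(dimethyl)silyl]oxy}-4,8-dimethylspiro[4.5]dec-7-ene-1-carbonitrile
Product: 17 1-[(1S,4S,5S,9S)-9-{[tert-butyl(dimethyl)silyl]oxy}-4,8-dimethylspiro[4.5]dec-7-en-1-yl]ethan-1-one, via N-lithio ketimine 15 (not isolated), via cis ketone 16 (not isolated)
Conditions: MeLi (3 equiv), Et2O, 0 °C → rt; aq. NH4Cl, then wet SiO2; NaOMe, MeOH, rt → 50 °C
Reagents that add atoms: methyllithium, [Li]C; water, O
Why: Addition of MeLi to the nitrile gives the N-lithio ketimine 15, which is hydrolysed on work-up to the methyl ketones 16 and 17 (the C1-epimeric nitrile carried with 14 feeds cis ketone 16), so C11 and its methyl group are in place; NaOMe then equilibrates C1 through the enolate. The 1,4-trans ketone 17 is expected to predominate, because in 16 the acetyl group shares one face of ring B with the C4 methyl and C10; 17 is separated and recovered 16 is returned to the equilibration, so C1 is set here.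

Step 10
Reactants: 17 1-[(1S,4S,5S,9S)-9-{[tert-butyl(dimethyl)silyl]oxy}-4,8-dimethylspiro[4.5]dec-7-en-1-yl]ethan-1-one
Product: 18 ethyl (2E)-3-[(1R,4S,5S,9S)-9-{[tert-butyl(dimethyl)silyl]oxy}-4,8-dimethylspiro[4.5]dec-7-en-1-yl]but-2-enoate
Conditions: (EtO)2P(O)CH2CO2Et, NaH, THF, reflux
Reagents that add atoms: triethyl phosphonoacetate, CCOC(=O)CP(=O)(OCC)OCC
Why: Horner–Wadsworth–Emmons olefination of a methyl ketone; the bulky ring substituent on C11 ends trans to the ester (E) and the minor Z isomer is removed by chromatography; the stabilised phosphonate anion is a weak base, and any enolisation at C1 that does occur returns mainly the more stable trans ketone.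

Step 11
Reactants: 18 ethyl (2E)-3-[(1R,4S,5S,9S)-9-{[tert-butyl(dimethyl)silyl]oxy}-4,8-dimethylspiro[4.5]dec-7-en-1-yl]but-2-enoate
Product: 19 ethyl (3R)-3-[(1R,4S,5S,9S)-9-{[tert-butyl(dimethyl)silyl]oxy}-4,8-dimethylspiro[4.5]dec-7-en-1-yl]butanoate
Conditions: Cu(OAc)2·H2O (5 mol %), (R)-DTBM-SEGPHOS (5.5 mol %), (EtO)2MeSiH, t-BuOH, toluene, 0 °C → rt
Reagents that add atoms: none
Why: Asymmetric conjugate reduction by a ligated hydride of monovalent copper formed from Cu(OAc)2 and the silane: syn hydrocupration of the E-enoate delivers hydride to the C11 face that gives 11R, and t-BuOH protonates the copper enolate, while the isolated C7=C8 alkene and the silyl ether stay inert. The ligand hand is chosen for that face; if the bulky chiral ring on C11 reverses the usual sense, the (S)-ligand is used instead.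

Step 12
Reactants: 19 ethyl (3R)-3-[(1R,4S,5S,9S)-9-{[tert-butyl(dimethyl)silyl]oxy}-4,8-dimethylspiro[4.5]dec-7-en-1-yl]butanoate
Product: 20 (3R)-3-[(1R,4S,5S,9S)-9-{[tert-butyl(dimethyl)silyl]oxy}-4,8-dimethylspiro[4.5]dec-7-en-1-yl]butan-1-ol
Conditions: LiAlH4, Et2O, 0 °C
Reagents that add atoms: none
Why: Hydride reduction of the ester to the primary alcohol C13–OH; the silyl ether, the alkene and all stereocentres are unaffected.

Step 13
Reactants: 20 (3R)-3-[(1R,4S,5S,9S)-9-{[tert-butyl(dimethyl)silyl]oxy}-4,8-dimethylspiro[4.5]dec-7-en-1-yl]butan-1-ol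
Product: 21 (3R)-3-[(1R,4S,5S,9S)-9-{[tert-butyl(dimethyl)silyl]oxy}-4,8-dimethylspiro[4.5]dec-7-en-1-yl]butyl 4-methylbenzenesulfonate
Conditions: TsCl, Et3N, DMAP (cat.), CH2Cl2, 0 °C → rt
Reagents that add atoms: 4-methylbenzenesulfonyl chloride, Cc1ccc(cc1)S(=O)(=O)Cl
Why: Sulfonylation of the unhindered primary alcohol activates C13 for the coupling.

Step 14
Reactants: 22 (2R)-3-bromo-2-methylpropan-1-ol
Product: 23 [(2R)-3-bromo-2-methylpropoxy](tert-butyl)dimethylsilane
Conditions: TBSCl, imidazole, CH2Cl2, 0 °C → rt
Reagents that add atoms: tert-butyldimethylsilyl chloride, CC(C)(C)[Si](C)(C)Cl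
Why: Silylation of the primary alcohol masks O16 for the organomagnesium step; the C15 stereocentre comes from the chiral pool and is not touched.

Step 15
Reactants: 21 (3R)-3-[(1R,4S,5S,9S)-9-{[tert-butyl(dimethyl)silyl]oxy}-4,8-dimethylspiro[4.5]dec-7-en-1-yl]butyl 4-methylbenzenesulfonate; 23 [(2R)-3-bromo-2-methylpropoxy](tert-butyl)dimethylsilane
Product: 25 tert-butyl({(2S,6R)-6-[(1R,4S,5S,9S)-9-{[tert-butyl(dimethyl)silyl]oxy}-4,8-dimethylspiro[4.5]dec-7-en-1-yl]-2-methylheptyl}oxy)dimethylsilane, via alkylmagnesium bromide 24 (not isolated)
Conditions: 23, Mg, THF, 40 °C; then 21, Li2CuCl4 (5 mol %), THF, −78 °C → rt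
Reagents that add atoms: none
Why: Kochi-type Li2CuCl4-catalysed coupling of a primary tosylate with a primary alkylmagnesium bromide forms C13–C14; neither carbon is stereogenic, so C11 and C15 are carried unchanged, and the γ-silyloxy group does not eliminate from the organomagnesium reagent.

Step 16
Reactants: 25 tert-butyl({(2S,6R)-6-[(1R,4S,5S,9S)-9-{[tert-butyl(dimethyl)silyl]oxy}-4,8-dimethylspiro[4.5]dec-7-en-1-yl]-2-methylheptyl}oxy)dimethylsilane
Product: 26 (2S,6R)-6-[(1R,4S,5S,9S)-9-hydroxy-4,8-dimethylspiro[4.5]dec-7-en-1-yl]-2-methylheptan-1-ol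
Conditions: Bu4NF, THF, rt → 40 °C
Reagents that add atoms: none
Why: Fluoride cleaves both silyl ethers under non-acidic conditions, which spares the ionisable allylic alcohol.

Step 17
Reactants: 26 (2S,6R)-6-[(1R,4S,5S,9S)-9-hydroxy-4,8-dimethylspiro[4.5]dec-7-en-1-yl]-2-methylheptan-1-ol
Product: 27 (2S,6R)-6-[(1R,4S,5S,9S)-9-hydroxy-4,8-dimethylspiro[4.5]dec-7-en-1-yl]-2-methylheptyl acetate
Conditions: AcCl (1.1 equiv), 2,4,6-collidine, CH2Cl2, −78 °C
Reagents that add atoms: acetyl chloride, CC(=O)Cl
Why: Selective acylation; the unhindered primary hydroxyl reacts far faster than the secondary allylic one, which is flanked by the C8 methyl and the neopentyl C10, so one equivalent at low temperature should give the monoacetate.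

## Compound list

1 | (3-methoxy-4-methylphenyl)boronic acid | Cc1ccc(cc1OC)B(O)O | starting material
2 | ethyl (E)-but-2-enoate | C/C=C/C(=O)OCC | starting material
3 | ethyl (3S)-3-(3-methoxy-4-methylphenyl)butanoate | CCOC(=O)C[C@H](C)c1ccc(C)c(OC)c1 | intermediate
4 | (3S)-3-(3-methoxy-4-methylphenyl)butan-1-ol | OCC[C@H](C)c1ccc(C)c(OC)c1 | intermediate
5 | 4-[(2S)-4-iodobutan-2-yl]-2-methoxy-1-methylbenzene | ICC[C@H](C)c1ccc(C)c(OC)c1 | intermediate
6 | acetonitrile | CC#N | starting material
7 | (cyanomethyl)lithium, LiCH2CN | [Li]CC#N | intermediate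
8 | (5S)-5-(3-methoxy-4-methylphenyl)hexanenitrile | N#CCCC[C@H](C)c1ccc(C)c(OC)c1 | intermediate
9 | tricarbonyl{η6-(5S)-5-(3-methoxy-4-methylphenyl)hexanenitrile}chromium; seen from the metal, C1' (ipso) → C2' → C3' (OMe) → C4' (CH3) runs clockwise (planar chirality not expressed in the SMILES) | N#CCCC[C@H](C)c1ccc(C)c(OC)c1.[Cr].[C-]#[O+].[C-]#[O+].[C-]#[O+] | intermediate
10 | lithium tricarbonyl(η5-cyclohexadienyl)chromate spiro adduct: C6–C10 dienyl anion of the 1-cyano-9-methoxy-4,8-dimethylspiro[4.5]decane skeleton, Cr anti to the new C1–C5 bond (both C1 epimers; one drawn) | N#C[C@H]1CC[C@H](C)[C@@]12[CH-]C=C(C)C(OC)=C2.[Cr].[C-]#[O+].[C-]#[O+].[C-]#[O+].[Li+] | intermediate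
11 | 9-methoxy-4,8-dimethylspiro[4.5]deca-7,9-diene-1-carbonitrile with ring B configured as in 12 (both C1 epimers; one drawn) | N#C[C@H]1CC[C@H](C)[C@@]12CC=C(C)C(OC)=C2 | intermediate
12 | (1S,4S,5S)-4,8-dimethyl-9-oxospiro[4.5]dec-7-ene-1-carbonitrile | N#C[C@H]1CC[C@H](C)[C@@]12CC=C(C)C(=O)C2 | intermediate
13 | (1S,4S,5S,9S)-9-hydroxy-4,8-dimethylspiro[4.5]dec-7-ene-1-carbonitrile | N#C[C@H]1CC[C@H](C)[C@@]12CC=C(C)[C@@H](O)C2 | intermediate
14 | (1S,4S,5S,9S)-9-{[tert-butyl(dimethyl)silyl]oxy}-4,8-dimethylspiro[4.5]dec-7-ene-1-carbonitrile | N#C[C@H]1CC[C@H](C)[C@@]12CC=C(C)[C@@H](O[Si](C)(C)C(C)(C)C)C2 | intermediate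
15 | N-lithio ketimine of ketones 16 and 17 (both C1 epimers) | [Li]N=C(C)C1CC[C@H](C)[C@@]12CC=C(C)[C@@H](O[Si](C)(C)C(C)(C)C)C2 | intermediate
16 | 1-[(1R,4S,5S,9S)-9-{[tert-butyl(dimethyl)silyl]oxy}-4,8-dimethylspiro[4.5]dec-7-en-1-yl]ethan-1-one (acetyl cis to the C4 methyl) | CC(=O)[C@@H]1CC[C@H](C)[C@@]12CC=C(C)[C@@H](O[Si](C)(C)C(C)(C)C)C2 | intermediate
17 | 1-[(1S,4S,5S,9S)-9-{[tert-butyl(dimethyl)silyl]oxy}-4,8-dimethylspiro[4.5]dec-7-en-1-yl]ethan-1-one (acetyl trans to the C4 methyl) | CC(=O)[C@H]1CC[C@H](C)[C@@]12CC=C(C)[C@@H](O[Si](C)(C)C(C)(C)C)C2 | intermediate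
18 | ethyl (2E)-3-[(1R,4S,5S,9S)-9-{[tert-butyl(dimethyl)silyl]oxy}-4,8-dimethylspiro[4.5]dec-7-en-1-yl]but-2-enoate | CCOC(=O)/C=C(\C)[C@H]1CC[C@H](C)[C@@]12CC=C(C)[C@@H](O[Si](C)(C)C(C)(C)C)C2 | intermediate
19 | ethyl (3R)-3-[(1R,4S,5S,9S)-9-{[tert-butyl(dimethyl)silyl]oxy}-4,8-dimethylspiro[4.5]dec-7-en-1-yl]butanoate | CCOC(=O)C[C@@H](C)[C@H]1CC[C@H](C)[C@@]12CC=C(C)[C@@H](O[Si](C)(C)C(C)(C)C)C2 | intermediate
20 | (3R)-3-[(1R,4S,5S,9S)-9-{[tert-butyl(dimethyl)silyl]oxy}-4,8-dimethylspiro[4.5]dec-7-en-1-yl]butan-1-ol | OCC[C@@H](C)[C@H]1CC[C@H](C)[C@@]12CC=C(C)[C@@H](O[Si](C)(C)C(C)(C)C)C2 | intermediate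
21 | (3R)-3-[(1R,4S,5S,9S)-9-{[tert-butyl(dimethyl)silyl]oxy}-4,8-dimethylspiro[4.5]dec-7-en-1-yl]butyl 4-methylbenzenesulfonate | Cc1ccc(cc1)S(=O)(=O)OCC[C@@H](C)[C@H]1CC[C@H](C)[C@@]12CC=C(C)[C@@H](O[Si](C)(C)C(C)(C)C)C2 | intermediate
22 | (2R)-3-bromo-2-methylpropan-1-ol | OC[C@@H](C)CBr | starting material
23 | [(2R)-3-bromo-2-methylpropoxy](tert-butyl)dimethylsilane | CC(C)(C)[Si](C)(C)OC[C@@H](C)CBr | intermediate
24 | bromo[(2R)-3-{[tert-butyl(dimethyl)silyl]oxy}-2-methylpropyl]magnesium | CC(C)(C)[Si](C)(C)OC[C@@H](C)C[Mg]Br | intermediate
25 | tert-butyl({(2S,6R)-6-[(1R,4S,5S,9S)-9-{[tert-butyl(dimethyl)silyl]oxy}-4,8-dimethylspiro[4.5]dec-7-en-1-yl]-2-methylheptyl}oxy)dimethylsilane | CC(C)(C)[Si](C)(C)OC[C@@H](C)CCC[C@@H](C)[C@H]1CC[C@H](C)[C@@]12CC=C(C)[C@@H](O[Si](C)(C)C(C)(C)C)C2 | intermediate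
26 | (2S,6R)-6-[(1R,4S,5S,9S)-9-hydroxy-4,8-dimethylspiro[4.5]dec-7-en-1-yl]-2-methylheptan-1-ol | OC[C@@H](C)CCC[C@@H](C)[C@H]1CC[C@H](C)[C@@]12CC=C(C)[C@@H](O)C2 | intermediate
27 | (2S,6R)-6-[(1R,4S,5S,9S)-9-hydroxy-4,8-dimethylspiro[4.5]dec-7-en-1-yl]-2-methylheptyl acetate | CC(=O)OC[C@@H](C)CCC[C@@H](C)[C@H]1CC[C@H](C)[C@@]12CC=C(C)[C@@H](O)C2 | target

## Step count and least certain steps

Total: 17 steps. The longest linear sequence is 16 steps (1–13 and 15–17). Step 14 prepares the C14–C16 fragment.

**Step 6 (key step).**
- Most likely to go wrong: reversal of the carbanion addition before the acid quench, which would return open complex or divert attack to an ortho carbon. The amide base may also remove the benzylic C4 proton, which would blur the C4/C5 relationship.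
- Fallback: the nitrile anion is replaced by an ester enolate. Ester enolates are established carbon nucleophiles for these complexes, and their adducts revert much less readily. The fallback sets out from nitrile 8 and comes back at ketone 17. Methanolysis of 8 (HCl, MeOH, then water) gives methyl (5S)-5-(3-methoxy-4-methylphenyl)hexanoate F1. Complexation and separation as in step 5 give its tricarbonylchromium complex F2 with the metal face of 9. Treatment with LiN(iPr)2, then CF3CO2H, ammonia and aqueous HCl as in step 6, gives methyl (1S,4S,5S)-4,8-dimethyl-9-oxospiro[4.5]dec-7-ene-1-carboxylate F3. CBS reduction as in step 7 gives the 9S-hydroxy ester F4, and silylation as in step 8 gives the silyl ether ester F5. Me(MeO)NH·HCl with i-PrMgCl converts F5 into the Weinreb amide F6. MeMgBr followed by NaOMe equilibration then returns to 17.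

**Step 5.**
- Most likely to go wrong: the two planar-chiral diastereomers differ only in the relation of the metal face to a benzylic centre that has no polar handle, so they may co-elute and co-crystallise.
- Fallback: the sorting is moved from the complexes to the spiro compounds. It sets out from 8 and comes back at 12. The unseparated mixture of 9 and the other-face complex is cyclised as in step 6. The product contains 12 (with its C1 epimer) and the C5-epimeric nitriles (4S,5R)-4,8-dimethyl-9-oxospiro[4.5]dec-7-ene-1-carbonitrile F7. These differ from 12 in the relation of two adjacent ring stereocentres and are removed by chromatography. The price is that the half of the material that passes through the other-face complex is not recycled.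

**Step 9.**
- Most likely to go wrong: MeLi may deprotonate the hindered nitrile at C1 and not add to it, so nitrile is returned on work-up. The C1 equilibrium may also lie less far on the side of 17 than expected, which costs recycling rounds.
- Fallback: the fallback sets out from 14 (with its C1 epimer) and comes back at 17. Reduction with iBu2AlH and hydrolysis give (1S,4S,5S,9S)-9-{[tert-butyl(dimethyl)silyl]oxy}-4,8-dimethylspiro[4.5]dec-7-ene-1-carbaldehyde F8. The aldehyde is a second point at which C1 can be equilibrated (K2CO3, MeOH) and the epimers separated. MeMgBr then gives the secondary alcohols F9, and Dess–Martin periodinane oxidises them to 17.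

**Step 10.**
- Most likely to go wrong: slow olefination at a carbonyl flanked by the quaternary C5, with competing enolisation and an E/Z mixture that lowers the supply of the E isomer needed for step 11.
- Fallback: the fallback sets out from 14 and comes back at 18. The aldehyde F8 described above is converted with the Ohira–Bestmann reagent (K2CO3, MeOH) into tert-butyl{[(1R,4S,5S,9S)-1-ethynyl-4,8-dimethylspiro[4.5]dec-7-en-9-yl]oxy}dimethylsilane F10. Negishi carboalumination (Me3Al, Cp2ZrCl2 cat., CH2Cl2), followed by n-BuLi and ClCO2Et, gives 18 with E geometry fixed by the syn addition.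

**Step 11.**
- Most likely to go wrong: the large chiral ring on C11 may slow hydrocupration or override the facial preference of the catalyst, leading to erosion or reversal of the selectivity at C11.
- Fallback: the fallback sets out from 18 and comes back at 20. iBu2AlH reduces the ester to (2E)-3-[(1R,4S,5S,9S)-9-{[tert-butyl(dimethyl)silyl]oxy}-4,8-dimethylspiro[4.5]dec-7-en-1-yl]but-2-en-1-ol F11. Hydroxyl-directed Noyori hydrogenation (H2, Ru(OAc)2[(R)-BINAP], MeOH) then gives 20. The sense of this hydrogenation for E-3,3-disubstituted allylic alcohols is well established, with the (R)-ligand corresponding to 11R here, and the alkene without a free hydroxyl (C7=C8) is left alone.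

## Further compounds

F1 | step 6 | methyl (5S)-5-(3-methoxy-4-methylphenyl)hexanoate | COC(=O)CCC[C@H](C)c1ccc(C)c(OC)c1
F2 | step 6 | tricarbonyl{η6-methyl (5S)-5-(3-methoxy-4-methylphenyl)hexanoate}chromium, metal face as in 9 | COC(=O)CCC[C@H](C)c1ccc(C)c(OC)c1.[Cr].[C-]#[O+].[C-]#[O+].[C-]#[O+]
F3 | step 6 | methyl (1S,4S,5S)-4,8-dimethyl-9-oxospiro[4.5]dec-7-ene-1-carboxylate | COC(=O)[C@H]1CC[C@H](C)[C@@]12CC=C(C)C(=O)C2
F4 | step 6 | methyl (1S,4S,5S,9S)-9-hydroxy-4,8-dimethylspiro[4.5]dec-7-ene-1-carboxylate | COC(=O)[C@H]1CC[C@H](C)[C@@]12CC=C(C)[C@@H](O)C2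
F5 | step 6 | methyl (1S,4S,5S,9S)-9-{[tert-butyl(dimethyl)silyl]oxy}-4,8-dimethylspiro[4.5]dec-7-ene-1-carboxylate | COC(=O)[C@H]1CC[C@H](C)[C@@]12CC=C(C)[C@@H](O[Si](C)(C)C(C)(C)C)C2
F6 | step 6 | (1S,4S,5S,9S)-9-{[tert-butyl(dimethyl)silyl]oxy}-N-methoxy-N,4,8-trimethylspiro[4.5]dec-7-ene-1-carboxamide | CON(C)C(=O)[C@H]1CC[C@H](C)[C@@]12CC=C(C)[C@@H](O[Si](C)(C)C(C)(C)C)C2
F7 | step 5 | (4S,5R)-4,8-dimethyl-9-oxospiro[4.5]dec-7-ene-1-carbonitrile (C5-epimeric series, both C1 epimers) | N#CC1CC[C@H](C)[C@]12CC=C(C)C(=O)C2
F8 | step 9 | (1S,4S,5S,9S)-9-{[tert-butyl(dimethyl)silyl]oxy}-4,8-dimethylspiro[4.5]dec-7-ene-1-carbaldehyde | O=C[C@H]1CC[C@H](C)[C@@]12CC=C(C)[C@@H](O[Si](C)(C)C(C)(C)C)C2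
F9 | step 9 | 1-[(1S,4S,5S,9S)-9-{[tert-butyl(dimethyl)silyl]oxy}-4,8-dimethylspiro[4.5]dec-7-en-1-yl]ethan-1-ol (both carbinol epimers) | CC(O)[C@H]1CC[C@H](C)[C@@]12CC=C(C)[C@@H](O[Si](C)(C)C(C)(C)C)C2
F10 | step 10 | tert-butyl{[(1R,4S,5S,9S)-1-ethynyl-4,8-dimethylspiro[4.5]dec-7-en-9-yl]oxy}dimethylsilane | C#C[C@H]1CC[C@H](C)[C@@]12CC=C(C)[C@@H](O[Si](C)(C)C(C)(C)C)C2
F11 | step 11 | (2E)-3-[(1R,4S,5S,9S)-9-{[tert-butyl(dimethyl)silyl]oxy}-4,8-dimethylspiro[4.5]dec-7-en-1-yl]but-2-en-1-ol | OC/C=C(\C)[C@H]1CC[C@H](C)[C@@]12CC=C(C)[C@@H](O[Si](C)(C)C(C)(C)C)C2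
A1 | alternative 1 | (4S,5S,9S)-9-{[tert-butyl(dimethyl)silyl]oxy}-4,8-dimethylspiro[4.5]dec-7-en-1-one | O=C1CC[C@H](C)[C@@]12CC=C(C)[C@@H](O[Si](C)(C)C(C)(C)C)C2
A2 | alternative 1 | (2Z,4S)-4-{[tert-butyl(dimethyl)silyl]oxy}-3-methyl-5-(5-oxocyclopent-1-en-1-yl)pent-2-en-1-yl acetate | O=C1CCC=C1C[C@H](O[Si](C)(C)C(C)(C)C)/C(C)=C\COC(C)=O
A3 | alternative 2 | tert-butyl({(2S,6R)-6-[(1R,4S,5S)-9-{[tert-butyl(dimethyl)silyl]oxy}-4-methylspiro[4.5]dec-9-en-1-yl]-2-methylheptyl}oxy)dimethylsilane | CC(C)(C)[Si](C)(C)OC[C@@H](C)CCC[C@@H](C)[C@H]1CC[C@H](C)[C@@]12CCCC(O[Si](C)(C)C(C)(C)C)=C2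
A4 | alternative 2 | tert-butyl({(2S,6R,7R)-7-[(3R)-3-{[tert-butyl(dimethyl)silyl]oxy}cyclohex-1-en-1-yl]-2,6-dimethylundec-10-en-1-yl}oxy)dimethylsilane | CC(C)(C)[Si](C)(C)OC[C@@H](C)CCC[C@@H](C)[C@@H](CCC=C)C1=C[C@H](O[Si](C)(C)C(C)(C)C)CCC1
A5 | alternative 3 | (1R,4S,5R)-1-[(2R,6S)-7-{[tert-butyl(dimethyl)silyl]oxy}-6-methylheptan-2-yl]-4,8-dimethyl-7-(trimethylsilyl)spiro[4.5]dec-7-en-9-one | CC(C)(C)[Si](C)(C)OC[C@@H](C)CCC[C@@H](C)[C@H]1CC[C@H](C)[C@@]12CC([Si](C)(C)C)=C(C)C(=O)C2
A6 | alternative 3 | (5R,8S)-5-[(2R,6S)-7-{[tert-butyl(dimethyl)silyl]oxy}-6-methylheptan-2-yl]-8-methylspiro[3.4]octan-2-one | CC(C)(C)[Si](C)(C)OC[C@@H](C)CCC[C@@H](C)[C@H]1CC[C@H](C)C12CC(=O)C2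
A7 | alternative 3 | trimethyl(prop-1-yn-1-yl)silane | CC#C[Si](C)(C)C
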